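In a one-step world where free monomer only adds to chains, a unit once placed stays placed, and that is how the first chemist reads this flask. The second chemist objects that chains also shed units.

free monomer 0.050 M; initiator 0.50 mM; time 12 h

- average number of monomer units in a chain (chains begun, living or dead) at 12 h
- part of the free monomer that has reacted at 12 h

- a step written with two of one species runs at k times the square of its concentration and takes two of it each time
- the average divides the monomer in chains by the number of chains begun, living and dead together
- run time (flask): 12 h

Each living end adds free monomer at ka[M] per minute, with ka = 102 L mol⁻¹ min⁻¹ and [M] the free monomer concentration, and sheds units at ku = 3.03 min⁻¹ whatever [M] is, as long as monomer in chains is there. So the comparison of the two rates turns on one concentration, here 0.0297 M: the ceiling [M]c = ku/ka, the equilibrium monomer concentration, above which a chain grows and below which it shrinks.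

The first chemist argues from the start. The charge cM stands at 1.68 times the ceiling, and the surplus of 0.0203 M spread over 0.50 mM of chains begun gives 40.6 units, so he expects a dp in the tens.

The second asks how the comparison drifts. The uncatalysed loss, with constant kx = 0.00541 min⁻¹, has a half-life of 2.1 h, short against 12 h. By that loss alone [M] reaches the ceiling at tx = ln(cM/[M]c)/kx = 1.60 h. Living ends die faster at first by pairing, whose first half-life of 0.288 h is shorter than the 1.6 h of their first-order death, but pairing slows as the ends thin. Taking 0.50 mM of ends as begun at once, pairing alone leaves 7.62 × 10⁻⁵ M at tx, fewer than were begun; first-order death lowers that further, but the reckoning has ends still there when the sign turns, and chains give units back.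

My reckoning sides with the second chemist: dp ends well under the first chemist's figure, though I can put no number on it, and nearly all of the free monomer has reacted.

The forecast gives dp 4 (from 1.5 to 8) and c 96.5% (from 95% to 98%), reasoning that “chains unzip until the ends are gone”.

The simulation gives dp 5.23 and c 96.9%.

    living end → dead end A (k1 = 0.00741 min⁻¹)
    monomer in chains + living end → free monomer + living end, rate k2*[living end] as long as [monomer in chains] is above zero (k2 = 3.03 min⁻¹)
    2 living end → dead end B (k3 = 57.8 L mol⁻¹ min⁻¹)
    free monomer + living end → monomer in chains + living end, rate k4*[living end]*[free monomer] (k4 = 102 L mol⁻¹ min⁻¹)
    free monomer + initiator → living end + monomer in chains (k5 = 10.2 L mol⁻¹ min⁻¹)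
    free monomer → uncatalysed product (k6 = 0.00541 min⁻¹)

In this flask, addition had half of its turnover done by 0.414 h, and after 1.20 h dp stood at 19.9, with free monomer at 0.0267 M, already under the ceiling, and living ends at 7.29 × 10⁻⁵ M. Chains then lost units while the ends dwindled, to 4.31 × 10⁻⁶ M after 6.00 h, when dp read 7.81. The first chemist's picture fits where monomer in chains outweighs uncatalysed product; the two hold the same share at the end at a charge of 0.148 M. The neighbour charged with 0.20 M, 6.73 times the ceiling, needs 5.88 h by the uncatalysed loss alone to reach it, and ends with dp 221 and 55.2% of its charge in chains.

The constants are assumed; no experiment stands behind them.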